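**Strategy.** Ring A (C1, C10–C14) is made from a 2-pyrone. The pyrone carbonyl becomes C9 on C10 and its ring oxygen sits on C13, so a copper-catalysed inverse-demand Diels–Alder reaction of allyl 4-methyl-2-oxopyran-3-carboxylate with benzyl isopropenyl ether forms C10–C11 and C12–C13 in one operation and sets the oxygenated quaternary C11. The temporary lactone bridge of the bicyclo[2.2.2]octene then leaves in an anti-SN2′ vinylation that creates quaternary C1 and the C13=C14 alkene, making C12 the only allylic methylene for C–H oxidation. Ring B is closed by chromium-mediated vinyl–aldehyde coupling at C6–C7 and the lactone by oxidative lactonisation.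

Key step: step 3

Remark on numbering: from compound 12 onward, positions are cited with the skeleton numbers of the target (ring A = C1, C10–C14; ring B = C1–C10; C15 and C20 are the methyls on C1 and C11, C16 the hydroxymethyl carbon on C5, C17/C18/C19 the lactone α-carbon, its methyl and the lactone carbonyl).
In step 3, whichever ligand antipode delivers the enantiomer drawn is used.

Step 1
Reactants: 1 diallyl malonate; 2 4,4-dimethoxybutan-2-one
Product: 3 diallyl 2-(4,4-dimethoxybutan-2-ylidene)malonate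
Conditions: TiCl4, pyridine, THF, 0 °C to rt
Reagents that add atoms: none
Why: Knoevenagel condensation of the malonate with the methyl ketone under TiCl4/pyridine, which should tolerate the dimethyl acetal at low temperature; no stereocentre is formed.

Step 2
Reactants: 3 diallyl 2-(4,4-dimethoxybutan-2-ylidene)malonate
Product: 4 allyl 4-methyl-2-oxo-2H-pyran-3-carboxylate
Conditions: HCO2H/H2O (4:1), 50 °C; then TsOH (cat.), toluene, reflux
Reagents that add atoms: water, O
Why: Acid hydrolysis of the acetal gives the aldehyde, whose (Z)-enol lactonises onto one allyl ester with loss of allyl alcohol (enol lactonisation to the 2-pyrone); no stereocentre is formed.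

Step 3
Reactants: 4 allyl 4-methyl-2-oxo-2H-pyran-3-carboxylate; 5 benzyl isopropenyl ether
Product: 6 allyl (1R,4R,8R)-8-(benzyloxy)-5,8-dimethyl-3-oxo-2-oxabicyclo[2.2.2]oct-5-ene-4-carboxylate (benzyloxy syn to the C5=C6 bridge)
Conditions: Cu(OTf)2 (10 mol%), 2,2′-isopropylidenebis(4-tert-butyl-2-oxazoline) (11 mol%; ligand enantiomer chosen for the (1R,4R,8R)-cycloadduct), 4 Å molecular sieves, CH2Cl2, −40 to 0 °C
Reagents that add atoms: none
Why: Inverse-electron-demand Diels–Alder reaction: divalent copper, bound in two-point fashion to the lactone and ester carbonyls of 4, lowers the pyrone LUMO, the nucleophilic CH2 terminus of 5 bonds to the pyrone δ-carbon (future C13, giving C12–C13) and the oxocarbenium-like carbon closes onto the ester-bearing carbon (C10–C11) in a concerted but asynchronous [4+2] event. The closest known reaction type is the bis(oxazoline)–copper-catalysed asymmetric cycloaddition of 3-carboalkoxy-2-pyrones with enol ethers. Ring A closes as the six-membered carbocycle of a bicyclo[2.2.2]octene by suprafacial [4+2] addition across C3 and C6 of the pyrone, the lactone being kept as a temporary bridge between C10 and C13. C10 and C13 are bridgeheads fixed by the cycloaddition itself, C11 is set by the endo orientation of the alkoxy group (under the diene, hence anti to the lactone bridge and later trans to C9), and the absolute sense should come from the tert-butyl groups of the ligand shielding one pyrone face. The step needs regio-, endo- and enantioselectivity: the first is secured by the polarisation of the 3-acyl pyrone (electrophilic δ-carbon) matched with the enol ether, the second by the alkoxy group, the third by the rigid copper chelate.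

Step 4
Reactants: 6 allyl ester cycloadduct
Product: 7 (1R,4R,8R)-8-(benzyloxy)-5,8-dimethyl-3-oxo-2-oxabicyclo[2.2.2]oct-5-ene-4-carboxylic acid
Conditions: Pd(PPh3)4 (3 mol%), morpholine, THF, rt
Reagents that add atoms: none
Why: Zerovalent-palladium-catalysed deallylation (π-allyl transfer to morpholine) should free the bridgehead acid without touching the lactone; the bridgehead position prevents thermal decarboxylation and no stereocentre changes.

Step 5
Reactants: 7 bridgehead carboxylic acid
Product: 9 (1R,4R,8R)-8-(benzyloxy)-5,8-dimethyl-2-oxabicyclo[2.2.2]oct-5-en-3-one, via Barton ester 8 (not isolated)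
Conditions: 1-hydroxypyridine-2(1H)-thione, DCC, DMAP (cat.), CH2Cl2, dark, rt; then t-BuSH, hν (tungsten lamp), benzene, rt
Reagents that add atoms: none
Why: Barton decarboxylation: the thiohydroxamate ester fragments under light to a bridgehead radical at C10 that takes hydrogen from t-BuSH, and the bicyclic frame allows hydrogen delivery only with retention, which fixes C10.

Step 6
Reactants: 9 benzyl ether lactone
Product: 10 (1R,4R,8R)-8-hydroxy-5,8-dimethyl-2-oxabicyclo[2.2.2]oct-5-en-3-one
Conditions: BCl3, pentamethylbenzene, CH2Cl2, −78 °C; MeOH quench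
Reagents that add atoms: none
Why: Lewis-acid debenzylation with a cation scavenger should cleave the O–benzyl bond (the benzyl cation is far better stabilised than a C11 cation next to the lactone-bearing carbon), leaving C11 untouched.

Step 7
Reactants: 10 tertiary alcohol
Product: 11 (1R,4R,8R)-5,8-dimethyl-3-oxo-2-oxabicyclo[2.2.2]oct-5-en-8-yl acetate
Conditions: Ac2O, Sc(OTf)3 (2 mol%), MeCN, −20 °C
Reagents that add atoms: acetic anhydride, CC(=O)OC(C)=O
Why: Sc(OTf)3-catalysed acetylation is one of the few acylations that reach hindered tertiary alcohols; C11 keeps its configuration and now carries the acetate of the target.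

Step 8
Reactants: 11 acetoxy lactone
Product: 12 (1R,2S,6R)-6-acetoxy-2-ethenyl-2,6-dimethylcyclohex-3-ene-1-carboxylic acid
Conditions: CH2=CHMgBr (4 equiv), CuBr·SMe2 (2 equiv), THF/Me2S, −78 to −30 °C; aq. NH4Cl, then pH 3
Reagents that add atoms: vinylmagnesium bromide, C=C[Mg]Br
Why: Anti-SN2′ substitution of the allylic lactone by a vinyl cuprate: SN2 attack at the bridgehead C13 is impossible, so the vinyl group should add to C1 on the face opposite the departing carboxylate, creating the C1 quaternary centre with vinyl trans to C9 and moving the alkene to C13=C14.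

Step 9
Reactants: 12 carboxylic acid
Product: 14 (1R,2R,3S)-3-ethenyl-2-formyl-1,3-dimethylcyclohex-4-en-1-yl acetate, via acid chloride 13 (not isolated)
Conditions: (COCl)2, DMF (cat.), CH2Cl2, 0 °C to rt; concentrate; LiAlH(OtBu)3 (1.1 equiv), THF, −78 °C
Reagents that add atoms: none
Why: Partial hydride reduction of an acid chloride: the hindered hydride reduces the acid chloride at −78 °C but not the tertiary acetate, and C10, flanked by two quaternary carbons, should not epimerise.

Step 10
Reactants: 14 aldehyde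
Product: 15 (1S,5S,6R)-5-ethenyl-6-formyl-1,5-dimethyl-2-oxocyclohex-3-en-1-yl acetate
Conditions: CrO3, 3,5-dimethylpyrazole, CH2Cl2, −20 °C
Reagents that add atoms: chromium trioxide, O=[Cr](=O)=O
Why: Allylic C–H oxidation with the CrO3–3,5-dimethylpyrazole complex: C12 is the only allylic CH2 (C1 is quaternary and the vinyl group has no allylic hydrogen), and anhydrous hexavalent-chromium–amine complexes should leave the aldehyde intact; no stereocentre is formed.

Step 11
Reactants: 16 3-(trimethylsilyl)prop-2-yn-1-ol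
Product: 17 (E)-2-[(trimethylsilyl)methylidene]pent-4-en-1-ol (silyl cis to the allyl group)
Conditions: CH2=CHCH2MgBr (3 equiv), CuI (10 mol%), THF, 0 °C to reflux; aq. NH4Cl
Reagents that add atoms: allylmagnesium bromide, C=CC[Mg]Br
Why: Hydroxyl-directed anti-carbomagnesiation of the propargylic alcohol: allyl adds to the carbon next to the carbinol and magnesium ends chelated at the silylated carbon, so after protonation the silyl group is cis to the allyl group, which fixes the later ring-cis C5=C6 geometry.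

Step 12
Reactants: 17 allylic alcohol
Product: 18 (E)-tert-butyldiphenyl({2-[(trimethylsilyl)methylidene]pent-4-en-1-yl}oxy)silane
Conditions: TBDPSCl, imidazole, DMF, rt
Reagents that add atoms: tert-butyl(chloro)diphenylsilane, CC(C)(C)[Si](Cl)(c1ccccc1)c1ccccc1
Why: Standard silyl ether formation on the primary alcohol; the vinylsilane geometry is untouched.

Step 13
Reactants: 15 enone aldehyde; 18 silyl diene (3 equiv)
Product: 19 (1S,5S,6R)-5-[(1E,4E)-4-{[(tert-butyldiphenylsilyl)oxy]methyl}-5-(trimethylsilyl)penta-1,4-dien-1-yl]-6-formyl-1,5-dimethyl-2-oxocyclohex-3-en-1-yl acetate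
Conditions: second-generation Hoveyda–Grubbs catalyst (10 mol%), CH2Cl2, 40 °C
Reagents that add atoms: none
Why: Olefin cross-metathesis between the hindered, non-dimerising vinyl group on quaternary C1 and the terminal alkene of 18 used in excess; the thermodynamically preferred (E)-C2=C3 alkene should result, and the trisubstituted vinylsilane and the enone are inert to the catalyst.

Step 14
Reactants: 20 methyl (S)-3-hydroxy-2-methylpropanoate
Product: 21 methyl (S)-3-[(tert-butyldimethylsilyl)oxy]-2-methylpropanoate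
Conditions: TBSCl, imidazole, CH2Cl2, rt
Reagents that add atoms: tert-butyl(chloro)dimethylsilane, CC(C)(C)[Si](C)(C)Cl
Why: Silyl ether protection of the primary alcohol; the future C17 stereocentre comes from the chiral pool and is not touched.

Step 15
Reactants: 21 silyloxy ester
Product: 23 (S)-4-[(tert-butyldimethylsilyl)oxy]-3-methylbutan-2-one, via Weinreb amide 22 (not isolated)
Conditions: MeNH(OMe)·HCl, iPrMgCl, THF, −20 °C; then MeMgBr, 0 °C
Reagents that add atoms: methylmagnesium bromide, C[Mg]Br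
Why: One-flask ester-to-ketone conversion through the Weinreb amide, whose stable magnesium chelate prevents over-addition; low temperature should avoid epimerisation of C17.

Step 16
Reactants: 23 methyl ketone
Product: 24 (S)-4-[(tert-butyldimethylsilyl)oxy]-3-methylbut-1-en-2-yl trifluoromethanesulfonate
Conditions: KN(SiMe3)2, THF, −78 °C; PhNTf2
Reagents that add atoms: N-phenylbis(trifluoromethanesulfonimide), O=S(=O)(N(c1ccccc1)S(=O)(=O)C(F)(F)F)C(F)(F)F
Why: Kinetic deprotonation of the methyl group by the hindered amide base and O-triflation should give the less substituted enol triflate without disturbing the adjacent C17 centre.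

Step 17
Reactants: 19 enone aldehyde with side chain; 24 enol triflate
Product: 25 C9 allylic alcohol: 19 whose aldehyde carbon has become C9H(OH) bearing the C8(=C7H2)–C17H(CH3)–C19H2OTBS chain (C9 and C17 configured as in 36)
Conditions: CrCl2 (4 equiv), NiCl2 (5 mol%), (S)-configured oxazoline–sulfonamide ligand, Et3N, THF, rt
Reagents that add atoms: none
Why: Nozaki–Hiyama–Kishi coupling, chemoselective for the aldehyde over the enone and acetate; the chiral sulfonamide ligand on chromium should control the face of the hindered aldehyde and set C9.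

Step 18
Reactants: 25 allylic alcohol
Product: 26 C9 acetate of 25
Conditions: Ac2O, DMAP, Et3N, CH2Cl2, 0 °C to rt
Reagents that add atoms: acetic anhydride, CC(=O)OC(C)=O
Why: DMAP-catalysed acetylation of the secondary allylic alcohol installs the C9 acetate of the target; C9 is retained.

Step 19
Reactants: 26 vinylsilane
Product: 27 vinyl iodide: 26 with iodine in place of the trimethylsilyl group at C6 (iodine cis to C4)
Conditions: N-iodosuccinimide, (CF3)2CHOH, 0 °C
Reagents that add atoms: N-iodosuccinimide, O=C1CCC(=O)N1I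
Why: Electrophilic iododesilylation (ipso substitution through the β-silyl cation) should be fastest at the vinylsilane and proceed with retention, so iodine stays cis to C4.

Step 20
Reactants: 27 vinyl iodide
Product: 28 (2R,3R)-2,3-epoxide of 27
Conditions: D-fructose-derived ketone catalyst (0.3 equiv), KHSO5, K2CO3, Bu4NHSO4, MeCN/dimethoxymethane/aq. borate buffer (pH 10.5), 0 °C
Reagents that add atoms: potassium peroxymonosulfate, [K+].[O-]S(=O)(=O)OO
Why: Shi epoxidation: the chiral dioxirane should epoxidise the trans-disubstituted C2=C3 alkene much faster than the 1,1-disubstituted, iodo-substituted and enone alkenes, and the spiro transition state of the D-fructose-derived ketone is expected to give the (2R,3R) trans epoxide.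

Step 21
Reactants: 28 epoxide
Product: 29 7,8-diol: 28 with C8(OH)–C7H2OH in place of C8=C7H2 (C8 hydroxyl anti to the C9 acetate)
Conditions: OsO4 (5 mol%), N-methylmorpholine N-oxide, acetone/H2O, rt
Reagents that add atoms: N-methylmorpholine N-oxide, C[N+]1([O-])CCOCC1; water, O
Why: Catalytic osmium tetroxide dihydroxylation of the only remaining electron-rich alkene; attack anti to the allylic C9 oxygen in the conformer with C9–H eclipsing the alkene (empirical rule for osmylation of allylic oxygen compounds) should place the C8 hydroxyl anti to the C9 acetate.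

Step 22
Reactants: 29 diol
Product: 30 C7 aldehyde with free tertiary C8 hydroxyl
Conditions: Dess–Martin periodinane, NaHCO3, CH2Cl2, 0 °C
Reagents that add atoms: none
Why: Dess–Martin oxidation converts the primary alcohol of the 1,2-diol to the aldehyde while the tertiary alcohol cannot react; C8 is quaternary, so no epimerisation is possible.

Step 23
Reactants: 30 α-hydroxy aldehyde
Product: 31 C8 trimethylsilyl ether of 30
Conditions: 1-(trimethylsilyl)imidazole, CH2Cl2, rt
Reagents that add atoms: 1-(trimethylsilyl)imidazole, C[Si](C)(C)n1ccnc1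
Why: Neutral silylation of the tertiary alcohol gives the α-silyloxy aldehyde needed for non-chelation control in the ring closure; no stereocentre changes.

Step 24
Reactants: 31 iodo aldehyde
Product: 32 macrocycle: ring B closed at C6–C7, with 7-OH, 8-OSiMe3, 19-OTBS and 16-OTBDPS (C7 as in 36)
Conditions: CrCl2 (20 equiv), NiCl2 (0.2 equiv), DMSO/THF (3:1), 2 mM, rt
Reagents that add atoms: none
Why: Intramolecular Nozaki–Hiyama–Kishi reaction at high dilution closes ring B; addition should follow the polar Felkin–Anh model (C8–OSi bond anti to the incoming vinylchromium, C9 in the inside position), which gives the 7,8-anti relationship of the target.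

Step 25
Reactants: 32 macrocycle
Product: 33 7,8,19-triol with the 16-OTBDPS ether retained
Conditions: HF·pyridine, pyridine, THF, 0 °C
Reagents that add atoms: none
Why: Buffered HF·pyridine should remove the tertiary trimethylsilyl and primary tert-butyldimethylsilyl ethers but not the more robust tert-butyldiphenylsilyl ether; no stereocentre changes.

Step 26
Reactants: 33 triol
Product: 35 16-O-tert-butyldiphenylsilyl ether of the target, via lactol 34 (not isolated)
Conditions: TEMPO (0.2 equiv), PhI(OAc)2 (3 equiv), CH2Cl2, rt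
Reagents that add atoms: none
Why: TEMPO/PhI(OAc)2 oxidative lactonisation: the primary C19 alcohol is oxidised selectively, the aldehyde is trapped by the C7 hydroxyl as a five-membered lactol and this is oxidised to the γ-lactone, leaving the tertiary C8 hydroxyl free.

Step 27
Reactants: 35 silyl ether
Product: 36 target compound (CNP0155754.2)
Conditions: Bu4NF, AcOH (1:1), THF, 0 °C to rt
Reagents that add atoms: none
Why: Fluoride-mediated desilylation buffered with acetic acid should free the C16 alcohol without acyl migration or β-elimination of the C8 hydroxyl.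

**Compound list**

1 | diallyl malonate | C=CCOC(=O)CC(=O)OCC=C | starting material
2 | 4,4-dimethoxybutan-2-one | CC(=O)CC(OC)OC | starting material
3 | diallyl 2-(4,4-dimethoxybutan-2-ylidene)malonate | COC(OC)CC(C)=C(C(=O)OCC=C)C(=O)OCC=C | intermediate
4 | allyl 4-methyl-2-oxo-2H-pyran-3-carboxylate | CC1=C(C(=O)OCC=C)C(=O)OC=C1 | intermediate
5 | benzyl isopropenyl ether | C=C(C)OCc1ccccc1 | starting material
6 | allyl (1R,4R,8R)-8-(benzyloxy)-5,8-dimethyl-3-oxo-2-oxabicyclo[2.2.2]oct-5-ene-4-carboxylate | O=C1O[C@@H]2C[C@@](C)(OCc3ccccc3)[C@@]1(C(=O)OCC=C)C(C)=C2 | intermediate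
7 | (1R,4R,8R)-8-(benzyloxy)-5,8-dimethyl-3-oxo-2-oxabicyclo[2.2.2]oct-5-ene-4-carboxylic acid | O=C1O[C@@H]2C[C@@](C)(OCc3ccccc3)[C@@]1(C(=O)O)C(C)=C2 | intermediate
8 | 2-thioxopyridin-1(2H)-yl ester of 7 (Barton ester) | O=C1O[C@@H]2C[C@@](C)(OCc3ccccc3)[C@@]1(C(=O)On3ccccc3=S)C(C)=C2 | intermediate
9 | (1R,4R,8R)-8-(benzyloxy)-5,8-dimethyl-2-oxabicyclo[2.2.2]oct-5-en-3-one | O=C1O[C@@H]2C[C@@](C)(OCc3ccccc3)[C@H]1C(C)=C2 | intermediate
10 | (1R,4R,8R)-8-hydroxy-5,8-dimethyl-2-oxabicyclo[2.2.2]oct-5-en-3-one | O=C1O[C@@H]2C[C@@](C)(O)[C@H]1C(C)=C2 | intermediate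
11 | (1R,4R,8R)-5,8-dimethyl-3-oxo-2-oxabicyclo[2.2.2]oct-5-en-8-yl acetate | O=C1O[C@@H]2C[C@@](C)(OC(C)=O)[C@H]1C(C)=C2 | intermediate
12 | (1R,2S,6R)-6-acetoxy-2-ethenyl-2,6-dimethylcyclohex-3-ene-1-carboxylic acid | OC(=O)[C@@H]1[C@](C)(C=CC[C@@]1(C)OC(C)=O)C=C | intermediate
13 | acid chloride of 12 | ClC(=O)[C@@H]1[C@](C)(C=CC[C@@]1(C)OC(C)=O)C=C | intermediate
14 | (1R,2R,3S)-3-ethenyl-2-formyl-1,3-dimethylcyclohex-4-en-1-yl acetate | O=C[C@@H]1[C@](C)(C=CC[C@@]1(C)OC(C)=O)C=C | intermediate
15 | (1S,5S,6R)-5-ethenyl-6-formyl-1,5-dimethyl-2-oxocyclohex-3-en-1-yl acetate | O=C[C@@H]1[C@](C)(C=CC(=O)[C@@]1(C)OC(C)=O)C=C | intermediate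
16 | 3-(trimethylsilyl)prop-2-yn-1-ol | C[Si](C)(C)C#CCO | starting material
17 | (E)-2-[(trimethylsilyl)methylidene]pent-4-en-1-ol | C[Si](C)(C)/C=C(\CC=C)CO | intermediate
18 | (E)-tert-butyldiphenyl({2-[(trimethylsilyl)methylidene]pent-4-en-1-yl}oxy)silane | C[Si](C)(C)/C=C(\CC=C)CO[Si](c1ccccc1)(c1ccccc1)C(C)(C)C | intermediate
19 | (1S,5S,6R)-5-[(1E,4E)-4-{[(tert-butyldiphenylsilyl)oxy]methyl}-5-(trimethylsilyl)penta-1,4-dien-1-yl]-6-formyl-1,5-dimethyl-2-oxocyclohex-3-en-1-yl acetate | O=C[C@@H]1[C@](C)(C=CC(=O)[C@@]1(C)OC(C)=O)/C=C/C/C(CO[Si](c1ccccc1)(c1ccccc1)C(C)(C)C)=C\[Si](C)(C)C | intermediate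
20 | methyl (S)-3-hydroxy-2-methylpropanoate | OC[C@H](C)C(=O)OC | starting material
21 | methyl (S)-3-[(tert-butyldimethylsilyl)oxy]-2-methylpropanoate | CC(C)(C)[Si](C)(C)OC[C@H](C)C(=O)OC | intermediate
22 | (S)-3-[(tert-butyldimethylsilyl)oxy]-N-methoxy-N,2-dimethylpropanamide | CC(C)(C)[Si](C)(C)OC[C@H](C)C(=O)N(C)OC | intermediate
23 | (S)-4-[(tert-butyldimethylsilyl)oxy]-3-methylbutan-2-one | CC(C)(C)[Si](C)(C)OC[C@H](C)C(C)=O | intermediate
24 | (S)-4-[(tert-butyldimethylsilyl)oxy]-3-methylbut-1-en-2-yl trifluoromethanesulfonate | CC(C)(C)[Si](C)(C)OC[C@H](C)C(=C)OS(=O)(=O)C(F)(F)F | intermediate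
25 | C9 allylic alcohol (C9H(OH)–C8(=C7H2)–C17–C19H2OTBS chain on C10; silyl dienyl chain on C1) | O[C@@H](C(=C)[C@@H](C)CO[Si](C)(C)C(C)(C)C)[C@@H]1[C@](C)(C=CC(=O)[C@@]1(C)OC(C)=O)/C=C/C/C(CO[Si](c1ccccc1)(c1ccccc1)C(C)(C)C)=C\[Si](C)(C)C | intermediate
26 | C9 acetate of 25 | CC(=O)O[C@@H](C(=C)[C@@H](C)CO[Si](C)(C)C(C)(C)C)[C@@H]1[C@](C)(C=CC(=O)[C@@]1(C)OC(C)=O)/C=C/C/C(CO[Si](c1ccccc1)(c1ccccc1)C(C)(C)C)=C\[Si](C)(C)C | intermediate
27 | C6 vinyl iodide (iodine cis to C4) | CC(=O)O[C@@H](C(=C)[C@@H](C)CO[Si](C)(C)C(C)(C)C)[C@@H]1[C@](C)(C=CC(=O)[C@@]1(C)OC(C)=O)/C=C/C/C(CO[Si](c1ccccc1)(c1ccccc1)C(C)(C)C)=C\I | intermediate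
28 | (2R,3R)-epoxide of 27 | CC(=O)O[C@@H](C(=C)[C@@H](C)CO[Si](C)(C)C(C)(C)C)[C@@H]1[C@](C)(C=CC(=O)[C@@]1(C)OC(C)=O)[C@H]1O[C@@H]1C/C(CO[Si](c1ccccc1)(c1ccccc1)C(C)(C)C)=C\I | intermediate
29 | 7,8-diol | CC(=O)O[C@@H]([C@@](O)(CO)[C@@H](C)CO[Si](C)(C)C(C)(C)C)[C@@H]1[C@](C)(C=CC(=O)[C@@]1(C)OC(C)=O)[C@H]1O[C@@H]1C/C(CO[Si](c1ccccc1)(c1ccccc1)C(C)(C)C)=C\I | intermediate
30 | C7 aldehyde with free 8-OH | CC(=O)O[C@@H]([C@@](O)(C=O)[C@@H](C)CO[Si](C)(C)C(C)(C)C)[C@@H]1[C@](C)(C=CC(=O)[C@@]1(C)OC(C)=O)[C@H]1O[C@@H]1C/C(CO[Si](c1ccccc1)(c1ccccc1)C(C)(C)C)=C\I | intermediate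
31 | 8-O-trimethylsilyl ether of 30 | CC(=O)O[C@@H]([C@@](O[Si](C)(C)C)(C=O)[C@@H](C)CO[Si](C)(C)C(C)(C)C)[C@@H]1[C@](C)(C=CC(=O)[C@@]1(C)OC(C)=O)[C@H]1O[C@@H]1C/C(CO[Si](c1ccccc1)(c1ccccc1)C(C)(C)C)=C\I | intermediate
32 | macrocycle (7-OH, 8-OSiMe3, 19-OTBS, 16-OTBDPS) | CC(=O)O[C@@H]1[C@@H]2[C@](C)(C=CC(=O)[C@@]2(C)OC(C)=O)[C@H]2O[C@@H]2C/C(CO[Si](c3ccccc3)(c3ccccc3)C(C)(C)C)=C\[C@H](O)[C@@]1(O[Si](C)(C)C)[C@@H](C)CO[Si](C)(C)C(C)(C)C | intermediate
33 | 7,8,19-triol, 16-OTBDPS | CC(=O)O[C@@H]1[C@@H]2[C@](C)(C=CC(=O)[C@@]2(C)OC(C)=O)[C@H]2O[C@@H]2C/C(CO[Si](c3ccccc3)(c3ccccc3)C(C)(C)C)=C\[C@H](O)[C@@]1(O)[C@@H](C)CO | intermediate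
34 | C19 lactol | CC(=O)O[C@@H]1[C@@H]2[C@](C)(C=CC(=O)[C@@]2(C)OC(C)=O)[C@H]2O[C@@H]2C/C(CO[Si](c3ccccc3)(c3ccccc3)C(C)(C)C)=C\[C@@H]2OC(O)[C@H](C)[C@]21O | intermediate
35 | 16-O-tert-butyldiphenylsilyl ether of the target | CC(=O)O[C@@H]1[C@@H]2[C@](C)(C=CC(=O)[C@@]2(C)OC(C)=O)[C@H]2O[C@@H]2C/C(CO[Si](c3ccccc3)(c3ccccc3)C(C)(C)C)=C\[C@@H]2OC(=O)[C@H](C)[C@]21O | intermediate
36 | CNP0155754.2 (1S,2R,3R,5E,7S,8S,9R,10S,11S,17R) | CC(=O)O[C@@H]1[C@@H]2[C@](C)(C=CC(=O)[C@@]2(C)OC(C)=O)[C@H]2O[C@@H]2C/C(CO)=C\[C@@H]2OC(=O)[C@H](C)[C@]21O | target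

**Totals.** 27 steps in all; longest linear sequence 22 steps (steps 1–10, 13, 17–27).

**Steps most likely to fail**

Step 3: the asynchronous cycloaddition may stall after the first bond, the zwitterion collapsing by benzyl or proton transfer before the second bond closes between two fully substituted carbons, or the endo preference may be low. Fallback: from 4, the same two bonds would be made in one flask as a Mukaiyama–Michael/Mukaiyama aldol annulation. 2-(Trimethylsilyloxy)propene would add at the δ-carbon of 4 under Cu(OTf)2/bis(oxazoline) catalysis to give the silyl dienol ether of keto lactone F1. TiCl4 added at −78 °C would then close the aldol bond onto the methyl ketone and give, after aqueous work-up, bicyclic hydroxy lactone F2. Pd(PPh3)4/morpholine deallylation would give acid F3, and Barton decarboxylation as in step 5 returns to 10.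

Step 8: γ-attack of the cuprate on the fully substituted alkene carbon, on the face that also carries the C11 acetate, may be outrun by attack on the acetate or by reduction of the lactone. Fallback: from 9, the quaternary centre would be made by conjugate addition. Methanolysis (K2CO3, MeOH) would give hydroxy ester F4 and MnO2 oxidation enone F5. Conjugate addition of the vinyl cuprate anti to the adjacent ester, with trapping of the regiodefined enolate by PhNTf2, would give enol triflate F6. Reduction of the triflate (Pd(OAc)2, PPh3, HCO2H, Bu3N) would give diene ester F7 and iBu2AlH at −78 °C aldehyde F8. Debenzylation (BCl3, pentamethylbenzene) would give hydroxy aldehyde F9, and acetylation (Ac2O, DMAP) rejoins the route at 14.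

Step 24: the ten-membered ring closure may show poor facial selectivity at C7 because a chromium-chelated transition state competes with the Felkin–Anh one. Fallback: from 31, the cyclisation would be run regardless and the C7 stereocentre set by reduction instead. The C7 epimer mixture would be oxidised (Dess–Martin periodinane) to macrocyclic enone F10 and desilylated at C8 and C19 (HF·pyridine) to α-hydroxy enone F11. Zn(BH4)2 would then reduce the C7 ketone under chelation with the C8 hydroxyl, which directs hydride to the face giving the 7,8-anti diol, and this returns to 33.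

Further compounds
F1 | step 3 | allyl 4-methyl-2-oxo-6-(2-oxopropyl)-5,6-dihydro-2H-pyran-3-carboxylate (C6 configured as C13 of 10) | CC(=O)C[C@@H]1CC(C)=C(C(=O)OCC=C)C(=O)O1
F2 | step 3 | allyl (1R,4R,8R)-8-hydroxy-5,8-dimethyl-3-oxo-2-oxabicyclo[2.2.2]oct-5-ene-4-carboxylate | O=C1O[C@@H]2C[C@@](C)(O)[C@@]1(C(=O)OCC=C)C(C)=C2
F3 | step 3 | (1R,4R,8R)-8-hydroxy-5,8-dimethyl-3-oxo-2-oxabicyclo[2.2.2]oct-5-ene-4-carboxylic acid | O=C1O[C@@H]2C[C@@](C)(O)[C@@]1(C(=O)O)C(C)=C2
F4 | step 8 | methyl 6-(benzyloxy)-4-hydroxy-2,6-dimethylcyclohex-2-ene-1-carboxylate (C10, C11, C13 as in 9) | COC(=O)[C@@H]1C(C)=C[C@H](O)C[C@@]1(C)OCc1ccccc1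
F5 | step 8 | methyl 6-(benzyloxy)-2,6-dimethyl-4-oxocyclohex-2-ene-1-carboxylate | COC(=O)[C@@H]1C(C)=CC(=O)C[C@@]1(C)OCc1ccccc1
F6 | step 8 | methyl 6-(benzyloxy)-2-ethenyl-2,6-dimethyl-4-{[(trifluoromethyl)sulfonyl]oxy}cyclohex-3-ene-1-carboxylate | COC(=O)[C@@H]1[C@@](C)(C=C)C=C(OS(=O)(=O)C(F)(F)F)C[C@@]1(C)OCc1ccccc1
F7 | step 8 | methyl 6-(benzyloxy)-2-ethenyl-2,6-dimethylcyclohex-3-ene-1-carboxylate | COC(=O)[C@@H]1[C@@](C)(C=C)C=CC[C@@]1(C)OCc1ccccc1
F8 | step 8 | 6-(benzyloxy)-2-ethenyl-2,6-dimethylcyclohex-3-ene-1-carbaldehyde | O=C[C@@H]1[C@@](C)(C=C)C=CC[C@@]1(C)OCc1ccccc1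
F9 | step 8 | 2-ethenyl-6-hydroxy-2,6-dimethylcyclohex-3-ene-1-carbaldehyde | O=C[C@@H]1[C@@](C)(C=C)C=CC[C@@]1(C)O
F10 | step 24 | 7-oxo macrocycle (8-OSiMe3, 19-OTBS, 16-OTBDPS) | CC(=O)O[C@@H]1[C@@H]2[C@](C)(C=CC(=O)[C@@]2(C)OC(C)=O)[C@H]2O[C@@H]2C/C(CO[Si](c3ccccc3)(c3ccccc3)C(C)(C)C)=C\C(=O)[C@@]1(O[Si](C)(C)C)[C@@H](C)CO[Si](C)(C)C(C)(C)C
F11 | step 24 | 8,19-dihydroxy-7-oxo macrocycle (16-OTBDPS) | CC(=O)O[C@@H]1[C@@H]2[C@](C)(C=CC(=O)[C@@]2(C)OC(C)=O)[C@H]2O[C@@H]2C/C(CO[Si](c3ccccc3)(c3ccccc3)C(C)(C)C)=C\C(=O)[C@@]1(O)[C@@H](C)CO
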